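**Retrosynthetic overview**

1. Integracin D is cut at the C–C bond between the benzoate-bearing methine carbon and the neighbouring CH2 of the seven-carbon tether to the sulfated resorcinol ring (ring B). A four-component nickel-catalysed stereoconvergent hydroalkylation (aroyl bromide 12 + butanal 5 + aryl heptene 15 + hydrosilane) forms the ester C–O bond, this C–C bond and the S stereocentre in one operation.
2. Enabling feature: that methine carbon is O-acylated, so it is the carbonyl carbon of butanal at the acetal level and gives an α-acyloxyalkyl radical. The CH2 beside it starts an unfunctionalised (CH2)7 tether, so it and its neighbour can come from a vinyl group. The same O-acyl methine (n-propyl on one side, 7-arylheptyl on the other, S) recurs as the acetate on the side chain of the dihydroxybenzoate ring (ring A) and is made the same way with acetyl bromide.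
3. Both halves grow from one monomer, 5-(hept-6-enyl)resorcinol dibenzyl ether 4, echoing the presumed joining of two alkylresorcinol units. Ring A half: hydroalkylation, Vilsmeier–Haack formylation, Pinnick oxidation, acyl bromide. Ring B half: mono-debenzylation, silylation.
4. Endgame: desilylation, sulfation of the only free phenol, hydrogenolysis of three benzyl ethers.
5. No ring is formed in the route; both benzene rings come intact from 3,5-bis(benzyloxy)benzyl bromide.

Key step: step 8

Remark 1: the target is drawn as the free aryl hydrogen sulfate; the sulfate is carried as its sodium salt and protonated in the last operation.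
Remark 2: steps 2 and 8 create the same kind of stereocentre (n-propyl from the electrophile, arylheptyl from the olefin), so one antipode of the bis(oxazoline) ligand should give S in both; which antipode that is would be fixed on compound 8 (MTPA esters of the derived alcohol) before step 8 is run.

**Route**

Step 1
Reactants: 1 3,5-bis(benzyloxy)benzyl bromide; 2 6-bromohex-1-ene
Product: 4 1,3-bis(benzyloxy)-5-(hept-6-en-1-yl)benzene, via hex-5-en-1-ylmagnesium bromide 3 (not isolated)
Conditions: 2, Mg, THF, rt; then 1, Li2CuCl4 (cat.), THF, −78 → 0 °C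
Reagents that add atoms: none
Why: Copper-catalysed sp3–sp3 Grignard cross-coupling of a benzylic bromide with a primary alkylmagnesium bromide should proceed cleanly at low temperature, and benzyl ethers and the terminal olefin are inert to it.

Step 2
Reactants: 4 1,3-bis(benzyloxy)-5-(hept-6-en-1-yl)benzene; 5 butanal; 6 acetyl bromide
Product: 8 (S)-11-[3,5-bis(benzyloxy)phenyl]undecan-4-yl acetate, via 1-bromobutyl acetate 7 (not isolated)
Conditions: 5 + 6, neat, 0 °C → rt; then 4, NiBr2·glyme (cat.), chiral isopropylidene-bridged bis(oxazoline) L* (cat., antipode giving S), (EtO)3SiH, K3PO4·H2O, iPr2O–DMA, rt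
Reagents that add atoms: none
Why: Nickel-hydride-catalysed enantioconvergent hydroalkylation of a terminal olefin with a racemic 1-bromoalkyl ester: anti-Markovnikov Ni–H addition gives a primary alkylnickel that captures the 1-acetoxybutyl radical from 7, and the chiral ligand on nickel fixes the S configuration although the two alkyl arms are nearly the same size.

Step 3
Reactants: 8 (S)-11-[3,5-bis(benzyloxy)phenyl]undecan-4-yl acetate
Product: 10 (S)-11-[3,5-bis(benzyloxy)-2-formylphenyl]undecan-4-yl acetate, via aryl iminium chloride 9 (not isolated)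
Conditions: POCl3, DMF, 0 → 40 °C; then H2O, 0 °C → rt
Reagents that add atoms: N,N-dimethylformamide CN(C)C=O (formyl carbon); water O (formyl oxygen on hydrolysis)
Why: Vilsmeier–Haack formylation of a 5-alkylresorcinol diether should go to the ring carbon para to one benzyloxy group and ortho to the other (the two such positions are equivalent by symmetry) rather than to the more hindered carbon between the two ethers, and the acetate tolerates the conditions.

Step 4
Reactants: 10 (S)-11-[3,5-bis(benzyloxy)-2-formylphenyl]undecan-4-yl acetate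
Product: 11 2-[(S)-8-acetoxyundecyl]-4,6-bis(benzyloxy)benzoic acid
Conditions: NaClO2, NaH2PO4, 2-methyl-2-butene, t-BuOH–THF–H2O, 0 °C → rt
Reagents that add atoms: sodium chlorite [Na+].[O-]Cl=O
Why: Pinnick oxidation converts the hindered, electron-rich aryl aldehyde to the acid under buffered conditions, with the alkene scavenger trapping hypochlorous acid so that the ring is not chlorinated and the acetate and benzyl ethers stay intact.

Step 5
Reactants: 11 2-[(S)-8-acetoxyundecyl]-4,6-bis(benzyloxy)benzoic acid
Product: 12 2-[(S)-8-acetoxyundecyl]-4,6-bis(benzyloxy)benzoyl bromide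
Conditions: Me2C=C(Br)NMe2, CH2Cl2, 0 °C → rt; concentrated under high vacuum and used crude
Reagents that add atoms: 1-bromo-N,N,2-trimethylprop-1-en-1-amine CC(C)=C(Br)N(C)C
Why: Acyl halide formation with an α-haloenamine runs under neutral conditions (no HBr is released), which suits a hindered 2,6-disubstituted benzoic acid that carries benzyl ethers and an acetate.

Step 6
Reactants: 4 1,3-bis(benzyloxy)-5-(hept-6-en-1-yl)benzene
Product: 14 3-(benzyloxy)-5-(hept-6-en-1-yl)phenol, via sodium phenoxide 13 (not isolated)
Conditions: NaSEt, DMF, 110 °C, argon; then aq. HCl, 0 °C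
Reagents that add atoms: none
Why: Nucleophilic dealkylation of an aryl benzyl ether by thiolate (SN2 at the benzylic carbon) should stop after one cleavage, because the ring then carries a phenoxide and the second aryloxide would be a far poorer leaving group.

Step 7
Reactants: 14 3-(benzyloxy)-5-(hept-6-en-1-yl)phenol
Product: 15 1-(benzyloxy)-3-(hept-6-en-1-yl)-5-[(triisopropylsilyl)oxy]benzene
Conditions: TIPSCl, imidazole, DMF, rt
Reagents that add atoms: triisopropylsilyl chloride CC(C)[Si](Cl)(C(C)C)C(C)C
Why: Standard silylation of a phenol gives a bulky aryl silyl ether that marks the oxygen destined for sulfation and should withstand the phosphate base and silane of step 8.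

Step 8
Reactants: 12 2-[(S)-8-acetoxyundecyl]-4,6-bis(benzyloxy)benzoyl bromide; 5 butanal; 15 1-(benzyloxy)-3-(hept-6-en-1-yl)-5-[(triisopropylsilyl)oxy]benzene
Product: 17 (S)-11-[3-(benzyloxy)-5-(triisopropylsilyloxy)phenyl]undecan-4-yl 2-[(S)-8-acetoxyundecyl]-4,6-bis(benzyloxy)benzoate, via 1-bromobutyl aroate 16 (not isolated)
Conditions: 12 + 5 (1.1 equiv), CH2Cl2, 0 °C → rt; then diluted with iPr2O–DMA and added to 15 (1.5 equiv), NiBr2·glyme (cat.), bis(oxazoline) L* (cat., same antipode as in step 2), (EtO)3SiH, K3PO4·H2O, rt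
Reagents that add atoms: none
Why: The aroyl bromide 12 adds across the C=O bond of butanal (acylation at oxygen, return of bromide to carbon) to give the 1-bromobutyl aroate 16, so the hindered ester C–O bond is made without esterifying a secondary alcohol. A bis(oxazoline)-ligated nickel hydride, formed from NiBr2·glyme, the silane and the phosphate base, adds to the vinyl group of 15 in the anti-Markovnikov sense; low-valent nickel abstracts bromine from 16, the α-acyloxyalkyl radical is captured by the chiral alkylnickel species, and reductive elimination forms the C(sp3)–C(sp3) bond. The closest known reaction type is the nickel-catalysed enantioconvergent hydroalkylation of terminal olefins with racemic 1-bromoalkyl esters, including its four-component form from an aldehyde, an acyl bromide, an olefin and a hydrosilane. No ring is closed. The new S stereocentre is set by the ligand on nickel at the C–C bond-forming stage (both epimers of 16 converge through the planar radical), so the near-identical n-propyl and arylheptyl arms need not be told apart and the remote acetate stereocentre has no influence. The step needs linear regioselectivity, secured by the monosubstituted olefin, and chemoselectivity, secured because 15 carries the only C=C bond (the olefin of the other half was consumed in step 2) and the silyl ether, benzyl ethers, acetate and aryl C–O bonds are inert to the catalyst at room temperature.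

Step 9
Reactants: 17 (S)-11-[3-(benzyloxy)-5-(triisopropylsilyloxy)phenyl]undecan-4-yl 2-[(S)-8-acetoxyundecyl]-4,6-bis(benzyloxy)benzoate
Product: 18 (S)-11-[3-(benzyloxy)-5-hydroxyphenyl]undecan-4-yl 2-[(S)-8-acetoxyundecyl]-4,6-bis(benzyloxy)benzoate
Conditions: Bu4NF, AcOH, THF, 0 °C
Reagents that add atoms: none
Why: Fluoride-mediated cleavage of the aryl silyl ether is fast at 0 °C, and the acetic acid buffer protonates the phenoxide at once so that neither the acetate nor the benzoate is attacked.

Step 10
Reactants: 18 (S)-11-[3-(benzyloxy)-5-hydroxyphenyl]undecan-4-yl 2-[(S)-8-acetoxyundecyl]-4,6-bis(benzyloxy)benzoate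
Product: 20 sodium 3-(benzyloxy)-5-[(S)-8-({2-[(S)-8-acetoxyundecyl]-4,6-bis(benzyloxy)benzoyl}oxy)undecyl]phenyl sulfate, via pyridinium aryl sulfate 19 (not isolated)
Conditions: SO3·pyridine, pyridine, 40 °C; then aq. NaHCO3
Reagents that add atoms: sulfur trioxide–pyridine complex O=S(=O)=O.c1ccncc1; sodium hydrogen carbonate [Na+].OC(=O)[O-]
Why: O-sulfation of a phenol with SO3·pyridine is selective here because 18 has a single free hydroxyl group, and exchange to the sodium salt removes pyridine, which would otherwise slow the hydrogenolysis that follows.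

Step 11
Reactants: 20 sodium 3-(benzyloxy)-5-[(S)-8-({2-[(S)-8-acetoxyundecyl]-4,6-bis(benzyloxy)benzoyl}oxy)undecyl]phenyl sulfate
Product: 22 Integracin D, via integracin D sodium salt 21 (not isolated)
Conditions: H2 (1 atm), Pd/C, EtOAc–MeOH, rt; filtration; then 1 M HCl (1.0 equiv), 0 °C, reversed-phase desalting, kept cold
Reagents that add atoms: none
Why: Catalytic hydrogenolysis over palladium on carbon removes the three aryl benzyl ethers while the alkyl benzoate, the acetate and the aryl sulfate salt are left untouched, and one equivalent of acid then gives the hydrogen sulfate form.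

**Compound list**

1 | 3,5-bis(benzyloxy)benzyl bromide | BrCc1cc(OCc2ccccc2)cc(OCc2ccccc2)c1 | starting material
2 | 6-bromohex-1-ene | C=CCCCCBr | starting material
3 | hex-5-en-1-ylmagnesium bromide | C=CCCCC[Mg]Br | intermediate
4 | 1,3-bis(benzyloxy)-5-(hept-6-en-1-yl)benzene | C=CCCCCCc1cc(OCc2ccccc2)cc(OCc2ccccc2)c1 | intermediate
5 | butanal | CCCC=O | starting material
6 | acetyl bromide | CC(=O)Br | starting material
7 | 1-bromobutyl acetate (racemic) | CCCC(Br)OC(C)=O | intermediate
8 | (S)-11-[3,5-bis(benzyloxy)phenyl]undecan-4-yl acetate | CCC[C@@H](CCCCCCCc1cc(OCc2ccccc2)cc(OCc2ccccc2)c1)OC(C)=O | intermediate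
9 | N-{2-[(S)-8-acetoxyundecyl]-4,6-bis(benzyloxy)benzylidene}-N-methylmethanaminium chloride | CCC[C@@H](CCCCCCCc1cc(OCc2ccccc2)cc(OCc2ccccc2)c1C=[N+](C)C)OC(C)=O.[Cl-] | intermediate
10 | (S)-11-[3,5-bis(benzyloxy)-2-formylphenyl]undecan-4-yl acetate | CCC[C@@H](CCCCCCCc1cc(OCc2ccccc2)cc(OCc2ccccc2)c1C=O)OC(C)=O | intermediate
11 | 2-[(S)-8-acetoxyundecyl]-4,6-bis(benzyloxy)benzoic acid | CCC[C@@H](CCCCCCCc1cc(OCc2ccccc2)cc(OCc2ccccc2)c1C(=O)O)OC(C)=O | intermediate
12 | 2-[(S)-8-acetoxyundecyl]-4,6-bis(benzyloxy)benzoyl bromide | CCC[C@@H](CCCCCCCc1cc(OCc2ccccc2)cc(OCc2ccccc2)c1C(=O)Br)OC(C)=O | intermediate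
13 | sodium 3-(benzyloxy)-5-(hept-6-en-1-yl)phenoxide | C=CCCCCCc1cc([O-])cc(OCc2ccccc2)c1.[Na+] | intermediate
14 | 3-(benzyloxy)-5-(hept-6-en-1-yl)phenol | C=CCCCCCc1cc(O)cc(OCc2ccccc2)c1 | intermediate
15 | 1-(benzyloxy)-3-(hept-6-en-1-yl)-5-[(triisopropylsilyl)oxy]benzene | C=CCCCCCc1cc(OCc2ccccc2)cc(O[Si](C(C)C)(C(C)C)C(C)C)c1 | intermediate
16 | 1-bromobutyl 2-[(S)-8-acetoxyundecyl]-4,6-bis(benzyloxy)benzoate (both epimers at the brominated carbon) | CCC[C@@H](CCCCCCCc1cc(OCc2ccccc2)cc(OCc2ccccc2)c1C(=O)OC(Br)CCC)OC(C)=O | intermediate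
17 | (S)-11-[3-(benzyloxy)-5-(triisopropylsilyloxy)phenyl]undecan-4-yl 2-[(S)-8-acetoxyundecyl]-4,6-bis(benzyloxy)benzoate | CCC[C@@H](CCCCCCCc1cc(OCc2ccccc2)cc(OCc2ccccc2)c1C(=O)O[C@@H](CCC)CCCCCCCc1cc(OCc2ccccc2)cc(O[Si](C(C)C)(C(C)C)C(C)C)c1)OC(C)=O | intermediate
18 | (S)-11-[3-(benzyloxy)-5-hydroxyphenyl]undecan-4-yl 2-[(S)-8-acetoxyundecyl]-4,6-bis(benzyloxy)benzoate | CCC[C@@H](CCCCCCCc1cc(OCc2ccccc2)cc(OCc2ccccc2)c1C(=O)O[C@@H](CCC)CCCCCCCc1cc(OCc2ccccc2)cc(O)c1)OC(C)=O | intermediate
19 | pyridinium 3-(benzyloxy)-5-[(S)-8-({2-[(S)-8-acetoxyundecyl]-4,6-bis(benzyloxy)benzoyl}oxy)undecyl]phenyl sulfate | CCC[C@@H](CCCCCCCc1cc(OCc2ccccc2)cc(OCc2ccccc2)c1C(=O)O[C@@H](CCC)CCCCCCCc1cc(OCc2ccccc2)cc(OS(=O)(=O)[O-])c1)OC(C)=O.c1cc[nH+]cc1 | intermediate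
20 | sodium 3-(benzyloxy)-5-[(S)-8-({2-[(S)-8-acetoxyundecyl]-4,6-bis(benzyloxy)benzoyl}oxy)undecyl]phenyl sulfate | CCC[C@@H](CCCCCCCc1cc(OCc2ccccc2)cc(OCc2ccccc2)c1C(=O)O[C@@H](CCC)CCCCCCCc1cc(OCc2ccccc2)cc(OS(=O)(=O)[O-])c1)OC(C)=O.[Na+] | intermediate
21 | integracin D sodium salt | CCC[C@@H](CCCCCCCc1cc(O)cc(O)c1C(=O)O[C@@H](CCC)CCCCCCCc1cc(O)cc(OS(=O)(=O)[O-])c1)OC(C)=O.[Na+] | intermediate
22 | Integracin D | CCC[C@@H](CCCCCCCc1cc(O)cc(O)c1C(=O)O[C@@H](CCC)CCCCCCCc1cc(O)cc(OS(=O)(=O)O)c1)OC(C)=O | target

**Step count and risks**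

Total step count: 11. Longest linear sequence: 9 steps (steps 1, 2, 3, 4, 5, 8, 9, 10, 11).

Steps most likely to fail:

1. Step 8. The hindered aroyl bromide may add to butanal slowly. The bromoalkyl ester may collapse by attack of the ortho benzyloxy oxygen on the brominated carbon with loss of that benzyl group, or be reduced at the C–Br bond instead of coupling. The bulky 2,6-disubstituted aroyl group may also erode the stereoselectivity. The fallback sets out from olefin 15 and acid 11 and returns at 17; it keeps the same C–C bond construction but takes the aroyl group out of the nickel step and forms the ester bond separately. Olefin 15 would be coupled under the conditions of step 2, but with the antipodal ligand, with 1-bromobutyl acetate 7 (from 5 and 6) to give (R)-11-[3-(benzyloxy)-5-(triisopropylsilyloxy)phenyl]undecan-4-yl acetate F1. Reductive removal of the acetyl group (i-Bu2AlH, CH2Cl2, −78 °C) would give (R)-11-[3-(benzyloxy)-5-(triisopropylsilyloxy)phenyl]undecan-4-ol F2. A Mitsunobu esterification of this alcohol with acid 11 (PPh3, DIAD, toluene, 0 °C → rt), a reaction that copes well with 2,6-disubstituted benzoic acids, would then give 17 with inversion to S.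

2. Step 2. The small acetyl group may give insufficient enantioselectivity, the moisture-sensitive bromoalkyl acetate may hydrolyse before it couples, or chain walking of the alkylnickel may give branched isomers. The fallback sets out from Grignard reagent 3 and returns at 8, taking the stereocentre from the chiral pool. CuI-catalysed opening of commercial (S)-2-propyloxirane at its CH2 terminus by 3 would give (S)-undec-10-en-4-ol F3, and acetylation (Ac2O, pyridine, DMAP) would give (S)-undec-10-en-4-yl acetate F4. Hydroboration with 9-BBN would give (S)-11-(9-borabicyclo[3.3.1]nonan-9-yl)undecan-4-yl acetate F5, which would be coupled in the same flask with commercial 1,3-bis(benzyloxy)-5-bromobenzene in a B-alkyl Suzuki–Miyaura reaction (PdCl2(dppf), K3PO4, DMF–THF–H2O, rt → 50 °C) to give 8.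

3. Step 6. The thiolate may cleave both benzyl ethers or stop short of full conversion, and thiol may add to the terminal olefin if oxygen is not excluded. The fallback sets out from Grignard reagent 3 and commercial methyl 3-(benzyloxy)-5-hydroxybenzoate, in which the two oxygens are already differentiated, and returns at 15. Silylation (TIPSCl, imidazole, DMF) would give methyl 3-(benzyloxy)-5-(triisopropylsilyloxy)benzoate F6. Reduction (i-Bu2AlH, CH2Cl2, −78 → 0 °C) would give [3-(benzyloxy)-5-(triisopropylsilyloxy)phenyl]methanol F7. Appel bromination (CBr4, PPh3, CH2Cl2, 0 °C) would give 1-(benzyloxy)-3-(bromomethyl)-5-(triisopropylsilyloxy)benzene F8, and copper-catalysed coupling with 3 under the conditions of step 1 (Li2CuCl4 cat., THF, −78 → 0 °C) would give 15.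

**Further compounds**

F1 | step 8 | (R)-11-[3-(benzyloxy)-5-(triisopropylsilyloxy)phenyl]undecan-4-yl acetate | CCC[C@H](CCCCCCCc1cc(OCc2ccccc2)cc(O[Si](C(C)C)(C(C)C)C(C)C)c1)OC(C)=O
F2 | step 8 | (R)-11-[3-(benzyloxy)-5-(triisopropylsilyloxy)phenyl]undecan-4-ol | CCC[C@@H](O)CCCCCCCc1cc(OCc2ccccc2)cc(O[Si](C(C)C)(C(C)C)C(C)C)c1
F3 | step 2 | (S)-undec-10-en-4-ol | CCC[C@H](O)CCCCCC=C
F4 | step 2 | (S)-undec-10-en-4-yl acetate | CCC[C@@H](CCCCCC=C)OC(C)=O
F5 | step 2 | (S)-11-(9-borabicyclo[3.3.1]nonan-9-yl)undecan-4-yl acetate | CCC[C@@H](CCCCCCCB1C2CCCC1CCC2)OC(C)=O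
F6 | step 6 | methyl 3-(benzyloxy)-5-(triisopropylsilyloxy)benzoate | COC(=O)c1cc(OCc2ccccc2)cc(O[Si](C(C)C)(C(C)C)C(C)C)c1
F7 | step 6 | [3-(benzyloxy)-5-(triisopropylsilyloxy)phenyl]methanol | OCc1cc(OCc2ccccc2)cc(O[Si](C(C)C)(C(C)C)C(C)C)c1
F8 | step 6 | 1-(benzyloxy)-3-(bromomethyl)-5-(triisopropylsilyloxy)benzene | BrCc1cc(OCc2ccccc2)cc(O[Si](C(C)C)(C(C)C)C(C)C)c1
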